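**Plan**

- Numbering (daucane skeleton, used for every intermediate): C1 fusion carbon with CH3, C2 CHOAc, C3 CH2, C4 C(OH)(iPr), C5 fusion CH, C6 CHO-veratroyl, C7 CH2, C8(CH3)–C9 oxirane, C10 CHOH; five-membered ring C1–C5, seven-membered ring C1/C5–C10; β is the face of the C1 methyl group.
- Retrosynthesis: open the oxirane to the 8,9-diol and take that back to the C8=C9 alkene, remove both esters and return C6 and C10 to carbonyls; then cut C1–C5 and C8–C9 together, which opens both rings to an acyclic C15 chain; cut that chain at C1=C2 (cross-metathesis), C9–C10 (MeMgBr), C6–C7 (allylboration) and C3–C4 (Suzuki coupling).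
- Enabling feature: the C2 oxygen lies beside quaternary C1, and C10 and C6, the two carbons flanking the C1–C5 fusion bond, both carry oxygen. This is the imprint of a C1–C2 oxirane next to a C10 enol silane (masked 2-oxyallyl cation C9–C10–C1) facing a C5=C6(OSi)–C7=C8 diene.
- Forward: the C4 carbinol is made first and the chain is grown to an epoxy diketone; one Lewis acid step then closes the five- and seven-membered rings together; C6 is reduced and esterified, the C8=C9 enone is installed, C10–OH and the acetate follow, and the oxirane is closed last from the 8,9-diol.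
- Stereochemistry: C4 from Sharpless epoxidation and Red-Al opening; C1 and C2 from Shi epoxidation (C1 inverts in the ring closure); C5 from the cycloaddition; C6 and C10 by hydride delivery from O4 and O2; C8 by dihydroxylation anti to the C10 oxygen; C9 by inversion in the oxirane closure.

Key step: step 13

Remark on the chemistry: the C8 and C9 descriptors of the target put the oxirane oxygen β at C8 (C8 methyl α) and α at C9, that is, the oxirane is trans-fused to the seven-membered ring; the last five steps are laid out to give exactly this arrangement.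

**Route**

Step 1
Reactants: 1 4-methylpent-2-yn-1-ol
Product: 3 (2Z)-3-iodo-4-methylpent-2-en-1-ol, via cyclic alkenylaluminate 2 (not isolated)
Conditions: NaAlH2(OCH2CH2OMe)2 (Red-Al), THF, 0 °C to rt; then I2, −78 to 0 °C
Reagents that add atoms: iodine, II
Why: Alkoxide-directed trans-hydroalumination of the propargylic alcohol places aluminium on C4, and iodinolysis of the C–Al bond with retention should give only the Z vinyl iodide (directed hydroalumination–iodination).

Step 2
Reactants: 3 (2Z)-3-iodo-4-methylpent-2-en-1-ol; 4 allylboronic acid pinacol ester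
Product: 5 (2E)-3-(propan-2-yl)hexa-2,5-dien-1-ol
Conditions: Pd(PPh3)4 (5 mol%), CsF, THF, 65 °C
Reagents that add atoms: none
Why: Suzuki–Miyaura coupling of the vinyl iodide with the allylboronate forms C3–C4 with retention of alkene geometry, so the isopropyl group ends trans to CH2OH.

Step 3
Reactants: 5 (2E)-3-(propan-2-yl)hexa-2,5-dien-1-ol
Product: 6 [(2S,3S)-3-(propan-2-yl)-3-(prop-2-en-1-yl)oxiran-2-yl]methanol
Conditions: Ti(OiPr)4 (10 mol%), L-(+)-diethyl tartrate (12 mol%), t-BuOOH, 4 Å molecular sieves, CH2Cl2, −20 °C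
Reagents that add atoms: tert-butyl hydroperoxide, CC(C)(C)OO
Why: Sharpless asymmetric epoxidation of the 3,3-disubstituted allylic alcohol with the L-(+)-tartrate catalyst should give the (2S,3S)-oxirane (the sense seen with geraniol), which fixes C4, while the isolated terminal alkene is not touched.

Step 4
Reactants: 6 [(2S,3S)-3-(propan-2-yl)-3-(prop-2-en-1-yl)oxiran-2-yl]methanol
Product: 7 (3R)-3-(propan-2-yl)hex-5-ene-1,3-diol
Conditions: NaAlH2(OCH2CH2OMe)2, THF, 0 °C to rt
Reagents that add atoms: none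
Why: Red-Al opening of the 2,3-epoxy alcohol delivers hydride from the alkoxy-bound aluminium to C5 (the carbon next to CH2OH) and leaves the tertiary C4–O bond and its configuration intact, giving the 1,3-diol.

Step 5
Reactants: 7 (3R)-3-(propan-2-yl)hex-5-ene-1,3-diol
Product: 8 (3R)-3-(propan-2-yl)-1,3-bis(triethylsilyloxy)hex-5-ene
Conditions: Et3SiOTf (2.5 equiv), 2,6-lutidine, CH2Cl2, −78 to 0 °C
Reagents that add atoms: triethylsilyl trifluoromethanesulfonate, CC[Si](CC)(CC)OS(=O)(=O)C(F)(F)F
Why: Silylation with the silyl triflate covers both the primary and the hindered tertiary hydroxyl, so that the C4 oxygen is protected before any basic step and the C6 oxygen carries a group that step 9 can oxidise directly.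

Step 6
Reactants: 8 (3R)-3-(propan-2-yl)-1,3-bis(triethylsilyloxy)hex-5-ene; 9 2-methylprop-2-enal (methacrolein, excess)
Product: 10 (2E,5R)-2-methyl-5-(propan-2-yl)-5,7-bis(triethylsilyloxy)hept-2-enal
Conditions: second-generation Hoveyda–Grubbs catalyst (5 mol%), CH2Cl2, 40 °C
Reagents that add atoms: none
Why: Olefin cross-metathesis of the terminal alkene with the 1,1-disubstituted enal forms C1=C2, and conjugation should make the trisubstituted alkene E (C3 trans to the formyl group), the geometry on which the trans oxirane depends.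

Step 7
Reactants: 10 (2E,5R)-2-methyl-5-(propan-2-yl)-5,7-bis(triethylsilyloxy)hept-2-enal
Product: 11 (3E,6R)-3-methyl-6-(propan-2-yl)-6,8-bis(triethylsilyloxy)oct-3-en-2-ol (both C2 epimers)
Conditions: MeMgBr, THF, −78 °C
Reagents that add atoms: methylmagnesium bromide, C[Mg]Br
Why: Grignard 1,2-addition to the α-branched enal forms C9–C10; the new carbinol centre is oxidised away in step 9, so its configuration is irrelevant.

Step 8
Reactants: 11 (3E,6R)-3-methyl-6-(propan-2-yl)-6,8-bis(triethylsilyloxy)oct-3-en-2-ol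
Product: 12 1-{(2S,3S)-2-methyl-3-[(2S)-2-(propan-2-yl)-2,4-bis(triethylsilyloxy)butyl]oxiran-2-yl}ethan-1-ol (both carbinol epimers)
Conditions: enantiomer of the Shi ketone (from L-sorbose, 30 mol%), KHSO5 (as 2KHSO5·KHSO4·K2SO4), K2CO3, Bu4NHSO4, MeCN/(MeO)2CH2/aq. Na2B4O7 (pH 10.5), 0 °C
Reagents that add atoms: potassium peroxymonosulfate, [K+].[O-]S(=O)(=O)OO
Why: Shi asymmetric epoxidation of the E-trisubstituted alkene through the spiro dioxirane transition state; the L-series ketone should give the (S,S)-oxirane under catalyst control for both C10 epimers, setting C1 and C2.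

Step 9
Reactants: 12 1-{(2S,3S)-2-methyl-3-[(2S)-2-(propan-2-yl)-2,4-bis(triethylsilyloxy)butyl]oxiran-2-yl}ethan-1-ol
Product: 13 (3R)-4-[(2S,3R)-3-acetyl-3-methyloxiran-2-yl]-3-(propan-2-yl)-3-(triethylsilyloxy)butanal
Conditions: (COCl)2, DMSO, CH2Cl2, −78 to −40 °C; Et3N, −78 to −20 °C
Reagents that add atoms: none
Why: Swern oxidation turns the C10 carbinol into the methyl ketone and, in the same operation, converts the primary triethylsilyl ether at C6 directly into the aldehyde, while the tertiary silyl ether and the oxirane are expected to stay.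

Step 10
Reactants: 13 (3R)-4-[(2S,3R)-3-acetyl-3-methyloxiran-2-yl]-3-(propan-2-yl)-3-(triethylsilyloxy)butanal; 4 allylboronic acid pinacol ester
Product: 14 1-{(2R,3S)-3-[(2S)-4-hydroxy-2-(propan-2-yl)-2-(triethylsilyloxy)hept-6-en-1-yl]-2-methyloxiran-2-yl}ethan-1-one (both carbinol epimers)
Conditions: CH2Cl2, rt; aq. NaHCO3 work-up
Reagents that add atoms: none
Why: Uncatalysed allylboration through a closed six-membered transition state takes place at the aldehyde only, so C6–C7 forms without touching the hindered epoxy ketone.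

Step 11
Reactants: 14 1-{(2R,3S)-3-[(2S)-4-hydroxy-2-(propan-2-yl)-2-(triethylsilyloxy)hept-6-en-1-yl]-2-methyloxiran-2-yl}ethan-1-one
Product: 16 (2E,6R)-7-[(2S,3R)-3-acetyl-3-methyloxiran-2-yl]-6-(propan-2-yl)-6-(triethylsilyloxy)hept-2-en-4-one, via allyl ketone 15 (not isolated)
Conditions: Dess–Martin periodinane, NaHCO3, CH2Cl2, 0 °C to rt; then DBU (0.1 equiv), 0 °C
Reagents that add atoms: none
Why: Dess–Martin oxidation gives the β,γ-unsaturated ketone, and a catalytic amine base should move the double bond into conjugation as the thermodynamically preferred E-propenyl ketone.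

Step 12
Reactants: 16 (2E,6R)-7-[(2S,3R)-3-acetyl-3-methyloxiran-2-yl]-6-(propan-2-yl)-6-(triethylsilyloxy)hept-2-en-4-one
Product: 17 (2R,3S)-2-methyl-3-[(2S,3Z,5E)-2-(propan-2-yl)-2,4-bis(triethylsilyloxy)hepta-3,5-dien-1-yl]-2-[1-(triethylsilyloxy)ethenyl]oxirane
Conditions: LiN(iPr)2 (2.4 equiv), Et3SiCl (3 equiv, present from the start), THF, −78 °C
Reagents that add atoms: chlorotriethylsilane, CC[Si](Cl)(CC)CC
Why: Kinetic enolisation with in situ silylation gives the C9=C10 enol silane (C1 has no hydrogen) and, by α′-deprotonation at C5, the cross-conjugated 2-siloxydiene, whose Z geometry keeps C4 away from the propenyl group; immediate trapping should prevent β-elimination of the C4 silyloxy group.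

Step 13
Reactants: 17 (2R,3S)-2-methyl-3-[(2S,3Z,5E)-2-(propan-2-yl)-2,4-bis(triethylsilyloxy)hepta-3,5-dien-1-yl]-2-[1-(triethylsilyloxy)ethenyl]oxirane
Product: 18 2β,4β,6-tris(triethylsilyloxy)-5αH,8αH-dauc-6-en-10-one (trans-fused; 1β- and 8β-methyl, 4α-isopropyl)
Conditions: Et3SiOTf (0.15 equiv), CH2Cl2, −78 °C; Et3N quench
Reagents that add atoms: none
Why: Et3SiOTf silylates the oxirane oxygen and the C1–O bond ionises toward the neighbouring enol silane, so that a 2-siloxyallyl cation spans C9–C10–C1 while the oxygen stays on C2 as its triethylsilyl ether; the oxocarbenium ion left after ring formation passes Et3Si+ to the next oxirane, which keeps the triflate catalytic. The closest known reaction type is the Lewis acid-triggered intramolecular (4+3) cycloaddition of epoxy enol silanes with tethered dienes; the fully substituted oxirane carbon and the acyclic 2-siloxydiene are the features that go beyond the usual substrates. The five-membered ring closes by attack of diene terminus C5 on C1 anti to the leaving oxygen (endo with respect to the oxirane, exo with respect to the diene), and the seven-membered ring closes when the C6–C7–C8 siloxyallyl cation so formed is captured at C8 by enol silane carbon C9 (endo with respect to that allyl unit), in concert with the first bond or directly after it. C1 is fixed by inversion of the enantiopure oxirane carbon, which leaves its methyl group cis to the C2 oxygen; C5 is fixed by an approach with a chair-like tether and the diene anti to the siloxyallyl unit, which should give the trans fusion with C6 trans to the C4 isopropyl group; C8 follows from suprafacial addition to the diene (methyl β) and is deleted in step 18. The step needs C–C bond formation at C1 to be faster than capture by the C4 siloxy oxygen or loss of the oxirane configuration, which the weak donor ability of the hindered tertiary silyl ether, the carbon nucleophilicity of the siloxydiene terminus and the temperature of −78 °C should secure; each new bond joins an electron-poor carbon (tertiary C1, oxygen-stabilised C8) to an enol ether carbon (C5, C9).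

Step 14
Reactants: 18 2β,4β,6-tris(triethylsilyloxy)-5αH,8αH-dauc-6-en-10-one
Product: 19 2β,4β-dihydroxy-5αH,8αH-daucane-6,10-dione
Conditions: HF·pyridine, pyridine, THF, 0 °C to rt
Reagents that add atoms: none
Why: Fluoride-mediated desilylation cleaves the enol silane to the C6 ketone and both alkyl silyl ethers under mildly acidic conditions that should not provoke retro-aldol cleavage of the two β-hydroxy ketones.

Step 15
Reactants: 19 2β,4β-dihydroxy-5αH,8αH-daucane-6,10-dione
Product: 20 4β-hydroxy-2β-(triethylsilyloxy)-5αH,8αH-daucane-6,10-dione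
Conditions: Et3SiCl, imidazole, DMF, 0 °C
Reagents that add atoms: chlorotriethylsilane, CC[Si](Cl)(CC)CC
Why: Silylation distinguishes the secondary C2 hydroxyl from the tertiary C4 hydroxyl and blocks O2, so that only O4 can direct the next reduction.

Step 16
Reactants: 20 4β-hydroxy-2β-(triethylsilyloxy)-5αH,8αH-daucane-6,10-dione
Product: 21 4β,6α-dihydroxy-2β-(triethylsilyloxy)-5αH,8αH-daucan-10-one
Conditions: Me4NBH(OAc)3, MeCN/AcOH, −30 to −20 °C
Reagents that add atoms: none
Why: Evans–Saksena reduction: the alkoxyborohydride formed at O4 delivers hydride within a six-membered chair (C7 equatorial) to the β face of the C6 carbonyl, which should give the 6α-alcohol, while the C10 ketone, with no free hydroxyl nearby, is not reduced.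

Step 17
Reactants: 21 4β,6α-dihydroxy-2β-(triethylsilyloxy)-5αH,8αH-daucan-10-one; 22 3,4-dimethoxybenzoyl chloride
Product: 23 6α-(3,4-dimethoxybenzoyloxy)-4β-hydroxy-2β-(triethylsilyloxy)-5αH,8αH-daucan-10-one
Conditions: DMAP, pyridine, CH2Cl2, 0 °C to rt
Reagents that add atoms: none
Why: DMAP-catalysed acylation esterifies the only secondary hydroxyl present, since the tertiary C4 hydroxyl does not react under these conditions.

Step 18
Reactants: 23 6α-(3,4-dimethoxybenzoyloxy)-4β-hydroxy-2β-(triethylsilyloxy)-5αH,8αH-daucan-10-one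
Product: 24 6α-(3,4-dimethoxybenzoyloxy)-4β-hydroxy-2β-(triethylsilyloxy)-5αH-dauc-8-en-10-one
Conditions: IBX, 4-methoxypyridine N-oxide, DMSO, 25 °C
Reagents that add atoms: none
Why: IBX dehydrogenation of the ketone through its enol: C10 can enolise only toward C9 (C1 is quaternary) and the only β-hydrogen is on C8, so the C8=C9 enone should form and the C8 stereocentre disappears.

Step 19
Reactants: 24 6α-(3,4-dimethoxybenzoyloxy)-4β-hydroxy-2β-(triethylsilyloxy)-5αH-dauc-8-en-10-one
Product: 25 6α-(3,4-dimethoxybenzoyloxy)-2β,4β-dihydroxy-5αH-dauc-8-en-10-one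
Conditions: HF·pyridine, pyridine, THF, 0 °C
Reagents that add atoms: none
Why: Fluoride desilylation frees the C2 hydroxyl under non-basic conditions, which avoids retro-aldol cleavage of the β-hydroxy enone and elimination of the veratrate.

Step 20
Reactants: 25 6α-(3,4-dimethoxybenzoyloxy)-2β,4β-dihydroxy-5αH-dauc-8-en-10-one
Product: 26 2β-acetoxy-6α-(3,4-dimethoxybenzoyloxy)-4β,10α-dihydroxy-5αH-dauc-8-ene
Conditions: CH3CHO (10 equiv), SmI2 (0.3 equiv), THF, −10 °C
Reagents that add atoms: acetaldehyde, CC=O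
Why: Evans–Tishchenko reduction: the samarium-bound hemiacetal formed from the C2 hydroxyl and acetaldehyde transfers hydride intramolecularly (chair with C9 equatorial) to the β face of the C10 carbonyl, which should give the 10α-alcohol and leave the acetyl group on O2 in the same step.

Step 21
Reactants: 26 2β-acetoxy-6α-(3,4-dimethoxybenzoyloxy)-4β,10α-dihydroxy-5αH-dauc-8-ene
Product: 27 2β-acetoxy-6α-(3,4-dimethoxybenzoyloxy)-4β-hydroxy-10α-(triethylsilyloxy)-5αH-dauc-8-ene
Conditions: Et3SiCl, imidazole, DMAP (cat.), DMF, 0 °C to rt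
Reagents that add atoms: chlorotriethylsilane, CC[Si](Cl)(CC)CC
Why: Silylation with the silyl chloride and imidazole takes the secondary allylic C10 hydroxyl and leaves the tertiary C4 hydroxyl, and the silyl ether both steers the next step and keeps O10, which is trans to the later C9 leaving group, from closing an ordinary 9,10-oxirane.

Step 22
Reactants: 27 2β-acetoxy-6α-(3,4-dimethoxybenzoyloxy)-4β-hydroxy-10α-(triethylsilyloxy)-5αH-dauc-8-ene
Product: 28 2β-acetoxy-6α-(3,4-dimethoxybenzoyloxy)-4β,8β,9β-trihydroxy-10α-(triethylsilyloxy)-5αH-daucane (8α-methyl)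
Conditions: OsO4 (5 mol%), N-methylmorpholine N-oxide, MeSO2NH2, acetone/H2O, rt
Reagents that add atoms: N-methylmorpholine N-oxide, C[N+]1([O-])CCOCC1; water, O
Why: Upjohn dihydroxylation adds both oxygens to one face of the alkene, and by Kishi's empirical rule osmium tetroxide should approach anti to the allylic C10 silyloxy group, that is from the β face, which sets C8 as in the target (hydroxyl β, methyl α) and puts the C9 hydroxyl β, cis to it.

Step 23
Reactants: 28 2β-acetoxy-6α-(3,4-dimethoxybenzoyloxy)-4β,8β,9β-trihydroxy-10α-(triethylsilyloxy)-5αH-daucane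
Product: 29 2β-acetoxy-6α-(3,4-dimethoxybenzoyloxy)-4β,8β-dihydroxy-9β-(methanesulfonyloxy)-10α-(triethylsilyloxy)-5αH-daucane
Conditions: MsCl (1.2 equiv), Et3N, CH2Cl2, −30 °C
Reagents that add atoms: methanesulfonyl chloride, CS(=O)(=O)Cl
Why: Mesylation through sulfene should take the only secondary hydroxyl (C9) ahead of the hindered tertiary hydroxyls at C4 and C8 at low temperature and leaves the C9 configuration untouched.

Step 24
Reactants: 29 2β-acetoxy-6α-(3,4-dimethoxybenzoyloxy)-4β,8β-dihydroxy-9β-(methanesulfonyloxy)-10α-(triethylsilyloxy)-5αH-daucane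
Product: 30 2β-acetoxy-8β,9α-epoxy-6α-(3,4-dimethoxybenzoyloxy)-4β-hydroxy-10α-(triethylsilyloxy)-5αH-daucane (trans-fused oxirane, 8α-methyl)
Conditions: KN(SiMe3)2 (1.1 equiv), THF, −78 to 0 °C
Reagents that add atoms: none
Why: Proposed new method: the C8 alkoxide should displace the C9 mesylate from the rear (3-exo-tet Williamson closure), so that C9 is inverted to carry oxygen α while C8 keeps oxygen β, and with no antiperiplanar β-hydrogen available (C8 is fully substituted and H10 is syn to the mesylate) and O10 silylated neither an ordinary elimination nor a 9,10-closure is open; the closest known reaction type is the base-induced oxirane closure of vicinal hydroxy sulfonates, established for anti-disposed pairs on rings, and the extension is that the syn-disposed pair on a seven-membered ring must twist toward an antiperiplanar O–C8–C9–O arrangement to give a strained trans-fused oxirane, a ring fusion whose carbocyclic counterpart, trans-bicyclo[5.1.0]octane, is an isolable compound.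

Step 25
Reactants: 30 2β-acetoxy-8β,9α-epoxy-6α-(3,4-dimethoxybenzoyloxy)-4β-hydroxy-10α-(triethylsilyloxy)-5αH-daucane
Product: 31 2β-acetoxy-8β,9α-epoxy-6α-(3,4-dimethoxybenzoyloxy)-4β,10α-dihydroxy-5αH-daucane, (1R,2S,4S,5R,6R,8R,9R,10R)
Conditions: Bu4NF, AcOH (1:1), THF, 0 °C
Reagents that add atoms: none
Why: Fluoride-mediated desilylation with acetic acid as buffer frees the C10 hydroxyl under close to neutral conditions, so that the strained oxirane is not opened by acid and neither ester migrates under base.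

**Compound list**

1 | 4-methylpent-2-yn-1-ol | CC(C)C#CCO | starting material
2 | cyclic alkenylaluminate: sodium 2,2-bis(2-methoxyethoxy)-3-(propan-2-yl)-2,5-dihydro-1,2-oxaluminol-2-uide | CC(C)C1=CCO[Al-]1(OCCOC)OCCOC.[Na+] | intermediate
3 | (2Z)-3-iodo-4-methylpent-2-en-1-ol | OC/C=C(\I)C(C)C | intermediate
4 | allylboronic acid pinacol ester | C=CCB1OC(C)(C)C(C)(C)O1 | starting material
5 | (2E)-3-(propan-2-yl)hexa-2,5-dien-1-ol | OC/C=C(\CC=C)C(C)C | intermediate
6 | [(2S,3S)-3-(propan-2-yl)-3-(prop-2-en-1-yl)oxiran-2-yl]methanol | OC[C@@H]1O[C@@]1(CC=C)C(C)C | intermediate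
7 | (3R)-3-(propan-2-yl)hex-5-ene-1,3-diol | C=CC[C@](O)(C(C)C)CCO | intermediate
8 | (3R)-3-(propan-2-yl)-1,3-bis(triethylsilyloxy)hex-5-ene | C=CC[C@](O[Si](CC)(CC)CC)(C(C)C)CCO[Si](CC)(CC)CC | intermediate
9 | 2-methylprop-2-enal | C=C(C)C=O | starting material
10 | (2E,5R)-2-methyl-5-(propan-2-yl)-5,7-bis(triethylsilyloxy)hept-2-enal | O=C/C(C)=C/C[C@](O[Si](CC)(CC)CC)(C(C)C)CCO[Si](CC)(CC)CC | intermediate
11 | (3E,6R)-3-methyl-6-(propan-2-yl)-6,8-bis(triethylsilyloxy)oct-3-en-2-ol (both C2 epimers) | CC(O)/C(C)=C/C[C@](O[Si](CC)(CC)CC)(C(C)C)CCO[Si](CC)(CC)CC | intermediate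
12 | 1-{(2S,3S)-2-methyl-3-[(2S)-2-(propan-2-yl)-2,4-bis(triethylsilyloxy)butyl]oxiran-2-yl}ethan-1-ol (both carbinol epimers) | CC(O)[C@]1(C)O[C@H]1C[C@](O[Si](CC)(CC)CC)(C(C)C)CCO[Si](CC)(CC)CC | intermediate
13 | (3R)-4-[(2S,3R)-3-acetyl-3-methyloxiran-2-yl]-3-(propan-2-yl)-3-(triethylsilyloxy)butanal | CC(=O)[C@]1(C)O[C@H]1C[C@](O[Si](CC)(CC)CC)(C(C)C)CC=O | intermediate
14 | 1-{(2R,3S)-3-[(2S)-4-hydroxy-2-(propan-2-yl)-2-(triethylsilyloxy)hept-6-en-1-yl]-2-methyloxiran-2-yl}ethan-1-one (both carbinol epimers) | CC(=O)[C@]1(C)O[C@H]1C[C@](O[Si](CC)(CC)CC)(C(C)C)CC(O)CC=C | intermediate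
15 | allyl ketone: (6R)-7-[(2S,3R)-3-acetyl-3-methyloxiran-2-yl]-6-(propan-2-yl)-6-(triethylsilyloxy)hept-1-en-4-one | CC(=O)[C@]1(C)O[C@H]1C[C@](O[Si](CC)(CC)CC)(C(C)C)CC(=O)CC=C | intermediate
16 | (2E,6R)-7-[(2S,3R)-3-acetyl-3-methyloxiran-2-yl]-6-(propan-2-yl)-6-(triethylsilyloxy)hept-2-en-4-one | CC(=O)[C@]1(C)O[C@H]1C[C@](O[Si](CC)(CC)CC)(C(C)C)CC(=O)/C=C/C | intermediate
17 | (2R,3S)-2-methyl-3-[(2S,3Z,5E)-2-(propan-2-yl)-2,4-bis(triethylsilyloxy)hepta-3,5-dien-1-yl]-2-[1-(triethylsilyloxy)ethenyl]oxirane | C=C(O[Si](CC)(CC)CC)[C@]1(C)O[C@H]1C[C@](O[Si](CC)(CC)CC)(C(C)C)/C=C(O[Si](CC)(CC)CC)/C=C/C | intermediate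
18 | 2β,4β,6-tris(triethylsilyloxy)-5αH,8αH-dauc-6-en-10-one | O=C1C[C@H](C)C=C(O[Si](CC)(CC)CC)[C@@H]2[C@@](O[Si](CC)(CC)CC)(C(C)C)C[C@H](O[Si](CC)(CC)CC)[C@@]12C | intermediate
19 | 2β,4β-dihydroxy-5αH,8αH-daucane-6,10-dione | O=C1C[C@H](C)CC(=O)[C@@H]2[C@@](O)(C(C)C)C[C@H](O)[C@@]12C | intermediate
20 | 4β-hydroxy-2β-(triethylsilyloxy)-5αH,8αH-daucane-6,10-dione | O=C1C[C@H](C)CC(=O)[C@@H]2[C@@](O)(C(C)C)C[C@H](O[Si](CC)(CC)CC)[C@@]12C | intermediate
21 | 4β,6α-dihydroxy-2β-(triethylsilyloxy)-5αH,8αH-daucan-10-one | O=C1C[C@H](C)C[C@@H](O)[C@@H]2[C@@](O)(C(C)C)C[C@H](O[Si](CC)(CC)CC)[C@@]12C | intermediate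
22 | 3,4-dimethoxybenzoyl chloride | COc1ccc(C(=O)Cl)cc1OC | starting material
23 | 6α-(3,4-dimethoxybenzoyloxy)-4β-hydroxy-2β-(triethylsilyloxy)-5αH,8αH-daucan-10-one | O=C1C[C@H](C)C[C@@H](OC(=O)c3ccc(OC)c(OC)c3)[C@@H]2[C@@](O)(C(C)C)C[C@H](O[Si](CC)(CC)CC)[C@@]12C | intermediate
24 | 6α-(3,4-dimethoxybenzoyloxy)-4β-hydroxy-2β-(triethylsilyloxy)-5αH-dauc-8-en-10-one | O=C1C=C(C)C[C@@H](OC(=O)c3ccc(OC)c(OC)c3)[C@@H]2[C@@](O)(C(C)C)C[C@H](O[Si](CC)(CC)CC)[C@@]12C | intermediate
25 | 6α-(3,4-dimethoxybenzoyloxy)-2β,4β-dihydroxy-5αH-dauc-8-en-10-one | O=C1C=C(C)C[C@@H](OC(=O)c3ccc(OC)c(OC)c3)[C@@H]2[C@@](O)(C(C)C)C[C@H](O)[C@@]12C | intermediate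
26 | 2β-acetoxy-6α-(3,4-dimethoxybenzoyloxy)-4β,10α-dihydroxy-5αH-dauc-8-ene | O[C@H]1C=C(C)C[C@@H](OC(=O)c3ccc(OC)c(OC)c3)[C@@H]2[C@@](O)(C(C)C)C[C@H](OC(C)=O)[C@@]12C | intermediate
27 | 2β-acetoxy-6α-(3,4-dimethoxybenzoyloxy)-4β-hydroxy-10α-(triethylsilyloxy)-5αH-dauc-8-ene | CC[Si](CC)(CC)O[C@H]1C=C(C)C[C@@H](OC(=O)c3ccc(OC)c(OC)c3)[C@@H]2[C@@](O)(C(C)C)C[C@H](OC(C)=O)[C@@]12C | intermediate
28 | 2β-acetoxy-6α-(3,4-dimethoxybenzoyloxy)-4β,8β,9β-trihydroxy-10α-(triethylsilyloxy)-5αH-daucane (8α-methyl) | CC[Si](CC)(CC)O[C@H]1[C@H](O)[C@](C)(O)C[C@@H](OC(=O)c3ccc(OC)c(OC)c3)[C@@H]2[C@@](O)(C(C)C)C[C@H](OC(C)=O)[C@@]12C | intermediate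
29 | 2β-acetoxy-6α-(3,4-dimethoxybenzoyloxy)-4β,8β-dihydroxy-9β-(methanesulfonyloxy)-10α-(triethylsilyloxy)-5αH-daucane | CC[Si](CC)(CC)O[C@H]1[C@H](OS(C)(=O)=O)[C@](C)(O)C[C@@H](OC(=O)c3ccc(OC)c(OC)c3)[C@@H]2[C@@](O)(C(C)C)C[C@H](OC(C)=O)[C@@]12C | intermediate
30 | 2β-acetoxy-8β,9α-epoxy-6α-(3,4-dimethoxybenzoyloxy)-4β-hydroxy-10α-(triethylsilyloxy)-5αH-daucane (trans-fused oxirane, 8α-methyl) | COc1ccc(C(=O)O[C@@H]2C[C@@]3(C)O[C@@H]3[C@H](O[Si](CC)(CC)CC)[C@]3(C)[C@@H](OC(C)=O)C[C@](O)(C(C)C)[C@@H]23)cc1OC | intermediate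
31 | 2β-acetoxy-8β,9α-epoxy-6α-(3,4-dimethoxybenzoyloxy)-4β,10α-dihydroxy-5αH-daucane, (1R,2S,4S,5R,6R,8R,9R,10R) | COc1ccc(C(=O)O[C@@H]2C[C@@]3(C)O[C@@H]3[C@H](O)[C@]3(C)[C@@H](OC(C)=O)C[C@](O)(C(C)C)[C@@H]23)cc1OC | target

**Step count and risks**

Total: 25 steps. Longest linear sequence: 25 steps (1 to 31); compounds 4, 9 and 22 are used as purchased.

Step 24. What may go wrong: a 1,2-shift of the C8 methyl group or of C7 to C9 with loss of the mesylate (semipinacol rearrangement) outruns the strained 3-exo closure. Fallback (oxygen transfer to the E-cycloalkene instead of ring closure), setting out from 26. It rests on known reaction types: sensitised Z→E photoisomerisation of cycloheptenes with capture by AgNO3, and syn-stereospecific epoxidation by a dioxirane. Irradiation at 254 nm in a cooled flow reactor (−50 °C), with the veratrate as built-in aromatic ester sensitiser and continuous passage over AgNO3-impregnated silica, should give the silver nitrate complex of the E-configured C8=C9 alkene F1. Release of the alkene with NaCl in the presence of dimethyldioxirane (acetone/CH2Cl2, −60 °C) transfers oxygen to one face of the E double bond, which can only give a trans-fused oxirane. This comes back to the route at 31 and needs no protecting group on O10. Of the two helical forms of the E alkene only the one whose open face places oxygen β at C8 leads to 31, so the diastereomeric oxirane would have to be separated.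

Step 13. What may go wrong: the diene terminus C5 adds to C1 through the face that leads to the cis ring fusion (insufficient facial selectivity), so that the wrong C5 configuration is carried forward. Fallback (thermodynamic instead of kinetic control of C5), setting out from 17: the cycloaddition is run as in step 13 and the cis-fused cycloadduct F2 is treated with K2CO3 in MeOH. This methanolyses the enol silane to the cis-fused diketone F3 (not isolated) and equilibrates C5 beside the C6 ketone to the trans-fused diketone F4, in which the C5–C6 bond is trans to the C4 isopropyl group; the two alkyl silyl ethers block retro-aldol cleavage during the equilibration. Because it differs from the hydrolysed form of 18 only at C8, it is taken through the conditions of steps 14 to 17 as the 8-epi-diol F5, the 8-epi-silyl ether F6, the 8-epi-alcohol F7 and the 8-epi-veratrate F8. The dehydrogenation of step 18 then removes that centre and returns the material to the route at 24.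

Step 20. What may go wrong: hydride transfer from the hemiacetal to the neopentyl enone carbonyl is too slow, and retro-aldol cleavage of the β-hydroxy enone or acetyl migration takes over. Fallback (separate reduction and acylation), setting out from 25: Me4NBH(OAc)3 in MeCN/AcOH at −20 °C delivers hydride from the same C2 oxygen and should give the 2β,10α-diol F9. Et3SiCl and imidazole in DMF at −20 °C should silylate the allylic C10 hydroxyl first, to give the 10-silyl ether F10. That hydroxyl has an sp2 neighbour and lies trans to the angular methyl group, whereas the C2 hydroxyl is cis to it. Ac2O, DMAP and pyridine then acetylate the C2 hydroxyl and return the material to the route at 27.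

Further compounds
F1 | step 24 | silver nitrate complex of the E-configured C8=C9 alkene, (8E)-2β-acetoxy-6α-(3,4-dimethoxybenzoyloxy)-4β,10α-dihydroxy-5αH-dauc-8-ene·AgNO3 | O[C@H]1/C=C(\C)C[C@@H](OC(=O)c3ccc(OC)c(OC)c3)[C@@H]2[C@@](O)(C(C)C)C[C@H](OC(C)=O)[C@@]12C.[Ag+].[O-][N+](=O)[O-]
F2 | step 13 | cis-fused cycloadduct, 2β,4β,6-tris(triethylsilyloxy)-5βH,8βH-dauc-6-en-10-one | O=C1C[C@@H](C)C=C(O[Si](CC)(CC)CC)[C@H]2[C@@](O[Si](CC)(CC)CC)(C(C)C)C[C@H](O[Si](CC)(CC)CC)[C@@]12C
F3 | step 13 | cis-fused diketone, 2β,4β-bis(triethylsilyloxy)-5βH,8βH-daucane-6,10-dione | O=C1C[C@@H](C)CC(=O)[C@H]2[C@@](O[Si](CC)(CC)CC)(C(C)C)C[C@H](O[Si](CC)(CC)CC)[C@@]12C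
F4 | step 13 | trans-fused diketone, 2β,4β-bis(triethylsilyloxy)-5αH,8βH-daucane-6,10-dione | O=C1C[C@@H](C)CC(=O)[C@@H]2[C@@](O[Si](CC)(CC)CC)(C(C)C)C[C@H](O[Si](CC)(CC)CC)[C@@]12C
F5 | step 13 | 8-epi-diol, 2β,4β-dihydroxy-5αH,8βH-daucane-6,10-dione | O=C1C[C@@H](C)CC(=O)[C@@H]2[C@@](O)(C(C)C)C[C@H](O)[C@@]12C
F6 | step 13 | 8-epi-silyl ether, 4β-hydroxy-2β-(triethylsilyloxy)-5αH,8βH-daucane-6,10-dione | O=C1C[C@@H](C)CC(=O)[C@@H]2[C@@](O)(C(C)C)C[C@H](O[Si](CC)(CC)CC)[C@@]12C
F7 | step 13 | 8-epi-alcohol, 4β,6α-dihydroxy-2β-(triethylsilyloxy)-5αH,8βH-daucan-10-one | O=C1C[C@@H](C)C[C@@H](O)[C@@H]2[C@@](O)(C(C)C)C[C@H](O[Si](CC)(CC)CC)[C@@]12C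
F8 | step 13 | 8-epi-veratrate, 6α-(3,4-dimethoxybenzoyloxy)-4β-hydroxy-2β-(triethylsilyloxy)-5αH,8βH-daucan-10-one | O=C1C[C@@H](C)C[C@@H](OC(=O)c3ccc(OC)c(OC)c3)[C@@H]2[C@@](O)(C(C)C)C[C@H](O[Si](CC)(CC)CC)[C@@]12C
F9 | step 20 | 2β,10α-diol, 6α-(3,4-dimethoxybenzoyloxy)-2β,4β,10α-trihydroxy-5αH-dauc-8-ene | O[C@H]1C=C(C)C[C@@H](OC(=O)c3ccc(OC)c(OC)c3)[C@@H]2[C@@](O)(C(C)C)C[C@H](O)[C@@]12C
F10 | step 20 | 10-silyl ether, 6α-(3,4-dimethoxybenzoyloxy)-2β,4β-dihydroxy-10α-(triethylsilyloxy)-5αH-dauc-8-ene | CC[Si](CC)(CC)O[C@H]1C=C(C)C[C@@H](OC(=O)c3ccc(OC)c(OC)c3)[C@@H]2[C@@](O)(C(C)C)C[C@H](O)[C@@]12C
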